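Complex with one exchanged is the product we want from the red flask, and each one made costs one incoming ligand, from a charge of 0.700 equiv.

| setting | red | amber | flask |
|---|---|---|---|
| starting complex | 0.11 M | 0.11 M | 0.11 M |
| incoming ligand | 0.70 equiv | 0.70 equiv | 0.700 equiv |
| leaving ligand | 5 equiv | 5 equiv | 5.00 equiv |
| temperature | 60 °C | 66 °C | 60 °C |
| remark | the very flask that is asked about, followed so far | run made earlier |  |
| time |  |  | 8.0 d |

| run | time / d | complex with one exchanged / % | starting complex / % |
|---|---|---|---|
| red | 0.500 | 31.6 | 68.0 |
| red | 1.67 | 45.3 | 48.6 |
| red | 3.00 | 43.1 | 46.3 |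
| red | 4.00 | 43.0 | 46.2 |
| red | 6.00 | 41.6 | 44.7 |
| red | 8.00 | 38.2 | 43.7 |
| amber | 0.500 | 38.3 | 59.2 |
| amber | 1.67 | 44.8 | 46.6 |
| amber | 3.00 | 39.1 | 46.3 |
| amber | 4.00 | 35.4 | 45.4 |
| amber | 6.00 | 30.1 | 46.0 |
| amber | 8.00 | 26.2 | 43.9 |

(readings scatter by 1 percentage point)

- ash: at 8.0 d raise the temperature by 10 K, then wait 2.5 d
- cedar: change nothing and wait 2.5 d more
- oak: at 8.0 d take out 90% of the complex with one exchanged then present, then wait 2.5 d
- elm: at 8.0 d add incoming ligand, 100% of the amount charged, then wait 2.5 d

- complex with one exchanged that was removed still counts
- what was read earlier has a scatter of 1 percentage point, one standard deviation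
- a reading or a percentage of leaving ligand counts all its forms, free or not
- additions bring no volume worth counting

- complex with one exchanged, in percent of the starting complex first charged, at 8.0 d
- which option adds most complex with one exchanged ("none" when 2 percentage points or less is all one gets) (ash / cedar / oak / elm / none)
- complex with one exchanged present, with what was taken out counted in, in percent of the starting complex first charged, after cedar
- complex with one exchanged present, with what was taken out counted in, in percent of the starting complex first charged, after elm

The readings of starting complex stop near 46.0% in red and in amber, although amber at 66 °C falls faster at first, to 59.2% against 68.0%. We take this first exchange as settled and fold it into one number, the ligand reach, exchanges made per incoming ligand charged, counted from the loss of starting complex: 0.771. We read the common stop as incoming ligand being the limiting reagent, with the rest of its charge going elsewhere.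

One number is not enough. The reach counts exchange, yet red complex with one exchanged still slides from 43.1% to 38.2%. So we put the present value near that last reading and expect waiting to lose. On elm's fresh ligand the reach asks for 54.0% of new exchange, more than the starting complex we read as left, so we take it as pointing to a gain and put no figure on that gain for so short a wait. Ash and oak bring no ligand, so we choose elm.

The forecast gives 38.9% (37.7% to 40.1%), 36.5% after cedar, 60% after elm (52% to 69%), and chooses elm. It reads the stop differently from us: “it behaves as an equilibrium held back by excess leaving ligand”.

The flask gives 37.7%, 34.4% after cedar and 51.7% after elm; elm is best, adding 14 percentage points.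

    incoming ligand ⇌ dormant form (K = 36.0, k = 0.00940 h⁻¹, Ea = 112 kJ mol⁻¹, ΔH = −43.0 kJ mol⁻¹)
    complex with one exchanged → over-reaction product (k = 0.00160 h⁻¹, Ea = 119 kJ mol⁻¹)
    starting complex + incoming ligand ⇌ leaving ligand + complex with one exchanged (K = 120, k = 0.650 L mol⁻¹ h⁻¹, Ea = 91.0 kJ mol⁻¹, ΔH = −11.0 kJ mol⁻¹)
    crystals ⇌ leaving ligand, rate k4*(cs4 - [leaving ligand]) while solid is left; crystals form when [leaving ligand] > cs4 (solubility = 1.80 mM, k = 0.470 h⁻¹)
    complex with one exchanged + incoming ligand ⇌ leaving ligand + complex with two exchanged (K = 5.70, k = 0.140 L mol⁻¹ h⁻¹, Ea = 98.0 kJ mol⁻¹, ΔH = 2.00 kJ mol⁻¹)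
    (constants at 60 °C)

At 8.00 d this flask has 0.103% of its incoming ligand free beside 45.0% starting complex, and first and second exchanges together count 59.9% against the 54.0% that the reach gives from the readings of starting complex. The neighbouring flask, charged with 1.80 equiv of incoming ligand, gets the same reckoning: the reach asks 139% of exchange, in percent of starting complex charged. That flask ends with 3.30% starting complex and 37.6% complex with two exchanged, so its exchanges count 134%.

The numbers in the tables stem from a simulated flask with made-up constants; scatter was added.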